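Readings and results stem from a simulated flask with constants of no real substance, noise included.

A closed, stirred, isothermal vessel holds starting material, a little free catalyst and coupling partner, and the open intermediate in it first builds up and then is used up to product.

common to all: starting material 0.064 M
- north-west: coupling partner 0.95 equiv; free catalyst 0.36 mol%; run made earlier
- south: coupling partner 0.95 equiv; free catalyst 0.97 mol%; run made earlier
- teal: coupling partner 0.950 equiv; free catalyst 0.4 mol%; time 6.0 min
- amber: coupling partner 0.950 equiv; free catalyst 0.6 mol%; time 6.0 min
- violet: coupling partner 0.950 equiv; free catalyst 0.8 mol%; time 6.0 min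
- ochre: coupling partner 0.950 equiv; free catalyst 1.2 mol%; time 6.0 min

| run | time / min | open intermediate / % | product / % | starting material / % |
|---|---|---|---|---|
| north-west | 0.500 | 11.8 | 0 | 86.6 |
| north-west | 1.00 | 21.4 | 0.7 | 75.7 |
| north-west | 1.50 | 29.5 | 1.9 | 65.6 |
| north-west | 2.00 | 36.1 | 2.0 | 57.8 |
| north-west | 2.50 | 41.3 | 2.8 | 51.3 |
| north-west | 3.00 | 45.7 | 4.1 | 45.3 |
| south | 0.250 | 15.3 | 0 | 83.4 |
| south | 0.417 | 23.9 | 0.4 | 74.0 |
| south | 0.667 | 34.7 | 3.0 | 62.6 |
| south | 1.00 | 45.4 | 3.8 | 49.8 |
| south | 2.00 | 59.5 | 10.0 | 27.0 |
| south | 3.00 | 64.5 | 18.2 | 15.4 |

(each reading ± 0.5 percentage points)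

- the numbers in the tables scatter with a standard deviation of 0.5 percentage points
- "hardly changes" means that all values lie within two and a half points (for a concentration: within two and a half percent of the largest)

* amount of open intermediate at the end, in percent of the starting material charged for teal, amber, violet, ochre, in this order
* how the row runs (rises, then falls / hardly changes / falls all the way / falls, then rises / rises all the way)

Suppose the catalyst carries both steps, so that each goes with loading times time. A clock can then be defined: catalyst time is time multiplied by the loading and divided by teal's loading. South at 1.00 min has a catalyst time of 2.43 min and north-west at 3.00 min has 2.70 min, so the two clocks differ, but a constant for the fall of c(starting material), the logarithm of charge over reading per unit of catalyst time, can still be compared. It reads 0.287 min⁻¹ in south and 0.293 min⁻¹ in north-west, so on these two readings of starting material the clock holds about as closely as their scatter allows; for the using-up step it remains a supposition.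

Treating both steps as pseudo-first-order on this clock, the last south reading, at a catalyst time of 7.28 min, gives an opening constant of 0.257 min⁻¹. The last two south readings of product and open intermediate give a using-up constant of 0.0545 min⁻¹.

Open intermediate peaks where making equals using, at the peak catalyst time ln(opening constant / using-up constant) / (their difference), which is 7.65 min. At 6.0 min, teal stands at a catalyst time of 6.0 min, below the peak, and amber at 9.00 min, above it, so the row should rise and then fall.

My reckoning gives 64.4%, 65.1%, 60.2% and 46.3%. It holds the using-up constant fixed, although c(coupling partner) falls as product forms, so its late points may come out low.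

The forecast gave 58%, 60%, 58% and 51%, that is rises, then falls, with “a shallow maximum near 0.6 mol%”. The flask gives 61.2%, 63.9%, 62.0% and 54.3%, so rises, then falls, and ochre stands 8 percentage points above my reckoning.

    starting material + free catalyst → free catalyst + open intermediate (k = 1180 L mol⁻¹ min⁻¹)
    free catalyst + open intermediate ⇌ catalyst intermediate (K = 6.90 L mol⁻¹, k = 30000 L mol⁻¹ min⁻¹)
    coupling partner + catalyst intermediate → free catalyst + product (k = 660 L mol⁻¹ min⁻¹)
    2 starting material → homo dimer (k = 0.248 L mol⁻¹ min⁻¹)

In teal at 6.00 min, short of the peak catalyst time of 7.65 min, open intermediate is still made 1.62 times faster than it is used up, each step taken net, and the row turns at 0.59 mol%, a catalyst time of 8.81 min. Ochre at 3.00 min has a catalyst time of 9.00 min, past the peak and equal to amber's at 6.00 min, and the two flasks hold 65.0% and 63.9% open intermediate, with 10.3% and 9.93% starting material.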